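Ring A, the hexasubstituted phloroglucinol core, is disconnected at C8a–C8 and C6–C7 into 3-ethoxy-2-methylcyclobutenone and a siloxyalkyne that already carries the C1' stereocentre. One thermal operation closes ring A with all six substituents in place and delivers its three oxygens in different states: free phenol at C8a (future O1), silyl ether at C7, ethyl ether at C5. The alkyne comes from desymmetrised 3-isobutylglutaric anhydride; its side arm is kept at the acid oxidation level as an OBO ortho ester, so that after annulation it lactonises onto the C8a phenol and is ring-expanded to the syncarpic acid unit; acylation at C4a and Mitsunobu closure of ring C follow.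

Key step: step 7

Remark on the chemistry: the triketone unit is written as the enol drawn in the target; its enol forms interconvert by tautomerism and rotation about the C1'–ring bond and are treated as one compound. With this drawing C2 is R and C1' is S.

Remark on the chemistry: the alkyne side arm is carried as an ortho ester of the carboxylic acid and not as a protected primary alcohol. Carbon skeleton, key bonds and ring closure are unchanged, and no oxidation is needed next to the free, electron-rich phenol after the annulation.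

Abbreviations in names: OBO = 4-methyl-2,6,7-trioxabicyclo[2.2.2]octan-1-yl; TIPS = triisopropylsilyl; TES = triethylsilyl; "triketone enol" = 2-hydroxy-3,3,5,5-tetramethyl-4,6-dioxocyclohex-1-en-1-yl.

Step 1
Reactants: 1 3-isobutylglutaric anhydride
Product: 2 (3R)-3-(2-ethoxy-2-oxoethyl)-5-methylhexanoic acid
Conditions: quinine or quinidine (1.1 equiv; the alkaloid that gives the (R)-half-ester), EtOH (3 equiv), toluene, −50 °C; dilute HCl wash
Reagents that add atoms: ethanol, CCO
Why: Alkaloid-mediated desymmetrising alcoholysis of a prochiral 3-substituted glutaric anhydride, in which the quinuclidine base delivers ethanol to one enantiotopic carbonyl and so sets the future C1' centre as R; the two alkaloids give mirror-image half-esters, by analogy with other 3-alkylglutaric anhydrides, and the optical purity can be raised by crystallising an amine salt.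

Step 2
Reactants: 2 (3R)-3-(2-ethoxy-2-oxoethyl)-5-methylhexanoic acid
Product: 3 ethyl (3S)-5-methyl-3-{2-[(3-methyloxetan-3-yl)methoxy]-2-oxoethyl}hexanoate
Conditions: (3-methyloxetan-3-yl)methanol, DCC, 4-(dimethylamino)pyridine (cat.), CH2Cl2, 0 °C → rt
Reagents that add atoms: (3-methyloxetan-3-yl)methanol, CC1(CO)COC1
Why: Steglich esterification of the free acid, which leaves the ethyl ester and the stereocentre untouched (the descriptor changes only because the priorities change).

Step 3
Reactants: 3 ethyl (3S)-5-methyl-3-{2-[(3-methyloxetan-3-yl)methoxy]-2-oxoethyl}hexanoate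
Product: 4 ethyl (3S)-5-methyl-3-[(OBO)methyl]hexanoate
Conditions: BF3·OEt2 (0.25 equiv), CH2Cl2, −15 °C → rt; Et3N quench
Reagents that add atoms: none
Why: Lewis-acid rearrangement of an oxetanylmethyl ester to the bicyclic ortho ester (oxetane opening, capture of the cation by the ester carbonyl), which masks the acid against the amide base and the organolithium of the next two steps.

Step 4
Reactants: 4 ethyl (3S)-5-methyl-3-[(OBO)methyl]hexanoate
Product: 6 ethyl (3R)-2,2-dibromo-5-methyl-3-[(OBO)methyl]hexanoate, via monobromo ester 5 (not isolated)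
Conditions: LiN(i-Pr)2 (1.1 equiv), THF, −78 °C; BrCCl2CCl2Br (1.1 equiv); then LiN(i-Pr)2 (1.2 equiv), −78 °C; BrCCl2CCl2Br (1.2 equiv)
Reagents that add atoms: 1,2-dibromotetrachloroethane, BrC(Cl)(Cl)C(Cl)(Cl)Br
Why: Two successive ester enolate brominations with a positive-bromine donor at C2, the only enolisable position, should give the gem-dibromide needed for ynolate formation without involving the β-stereocentre.

Step 5
Reactants: 6 ethyl (3R)-2,2-dibromo-5-methyl-3-[(OBO)methyl]hexanoate
Product: 8 triisopropyl({(3R)-5-methyl-3-[(OBO)methyl]hex-1-yn-1-yl}oxy)silane, via lithium ynolate 7 (not isolated)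
Conditions: t-BuLi (4.2 equiv), THF, −78 → 0 °C; then TIPSCl (2.2 equiv), 0 °C → rt
Reagents that add atoms: chlorotriisopropylsilane, CC(C)[Si](Cl)(C(C)C)C(C)C
Why: Ynolate formation from an α,α-dibromo ester (two bromine–lithium exchanges, then loss of ethoxide from the ester dianion) followed by O-silylation with a bulky chlorosilane, a known route to siloxyalkynes; the ortho ester is inert to t-BuLi and the propargylic centre is never deprotonated.

Step 6
Reactants: 9 acetone; 10 1-ethoxypropyne
Product: 12 3-ethoxy-2-methylcyclobut-2-en-1-one, via ketene 11 (not isolated)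
Conditions: 9 cracked in a hot-wire ketene generator (about 700 °C); ketene stream passed into 10, CH2Cl2, 0 °C → rt
Reagents that add atoms: none
Why: Thermal [2+2] cycloaddition of ketene to an ynol ether, in which the nucleophilic methyl-bearing alkyne carbon attacks the ketene carbonyl carbon, so that methyl ends at C2 and ethoxy at C3 of the cyclobutenone.

Step 7
Reactants: 8 triisopropyl({(3R)-5-methyl-3-[(OBO)methyl]hex-1-yn-1-yl}oxy)silane; 12 3-ethoxy-2-methylcyclobut-2-en-1-one
Product: 17 5-ethoxy-4-methyl-2-[(2R)-4-methyl-1-(OBO)pentan-2-yl]-3-(TIPS-oxy)phenol, via vinylketene 13 (not isolated), via vinylcyclobutenone 14 (not isolated), via dienylketene 15 (not isolated), via cyclohexadienone 16 (not isolated)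
Conditions: 12 (1.3 equiv), toluene, 110 °C, then 145 °C (sealed tube)
Reagents that add atoms: none
Why: Danheiser benzannulation: 4π electrocyclic opening of 12 gives vinylketene 13, whose carbonyl carbon (future C8a) bonds to the alkyl-bearing alkyne carbon (future C8) and whose α-carbon (future C6) bonds to the siloxy carbon (future C7) in a regioselective [2+2] cycloaddition that gives 14. Opening of 14 gives dienylketene 15, 6π electrocyclisation (thermal, disrotatory) re-forms the C8a–C4a bond and thereby closes six-membered ring A, and tautomerisation of 16 gives the phenol. The closest known reaction type is the annulation of cyclobutenones with siloxyalkynes to resorcinol monosilyl ethers; the 3-alkoxy group should only raise the temperature needed for the first ring opening. No stereocentre is created, and the existing C1' centre is propargylic, not acidic, and should pass through neutral thermal conditions unchanged. The selectivity needed is the regiochemistry of the ketene–alkyne [2+2] step, which the polarisation of the siloxyalkyne secures: the side chain lands between the new phenol and the silyl ether, the methyl group between silyl ether and ethoxy group, and the C8a hydroxyl is left as the only free oxygen of ring A.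

Step 8
Reactants: 17 5-ethoxy-4-methyl-2-[(2R)-4-methyl-1-(OBO)pentan-2-yl]-3-(TIPS-oxy)phenol
Product: 19 (4R)-7-ethoxy-6-methyl-4-(2-methylpropyl)-5-(TIPS-oxy)-3,4-dihydro-2H-chromen-2-one, via triol monoester 18 (not isolated)
Conditions: pyridinium p-toluenesulfonate (cat.), THF/H2O, rt; then p-toluenesulfonic acid monohydrate (10 mol %), toluene, 70 °C
Reagents that add atoms: water, O
Why: Mild aqueous acid opens the ortho ester to ester 18, and acid-catalysed transesterification by the neighbouring C8a phenol then closes the six-membered dihydrocoumarin, helped by the C4 substituent and the flanking silyloxy group; only the C8a oxygen is free, so the lactone can form in one direction only.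

Step 9
Reactants: 19 (4R)-7-ethoxy-6-methyl-4-(2-methylpropyl)-5-(TIPS-oxy)-3,4-dihydro-2H-chromen-2-one
Product: 20 (4R)-8-bromo-7-ethoxy-6-methyl-4-(2-methylpropyl)-5-(TIPS-oxy)-3,4-dihydro-2H-chromen-2-one
Conditions: NBS (1.05 equiv), MeCN, 0 °C, dark
Reagents that add atoms: N-bromosuccinimide, O=C1CCC(=O)N1Br
Why: Electrophilic aromatic bromination at the only unsubstituted ring carbon (future C4a), which is ortho to the ethoxy group and para to the silyloxy group.

Step 10
Reactants: 20 (4R)-8-bromo-7-ethoxy-6-methyl-4-(2-methylpropyl)-5-(TIPS-oxy)-3,4-dihydro-2H-chromen-2-one; 21 2,2,4,4-tetramethylcyclobutane-1,3-dione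
Product: 25 6-[(1S)-1-{3-bromo-4-ethoxy-2-hydroxy-5-methyl-6-(TIPS-oxy)phenyl}-3-methylbutyl]-5-hydroxy-2,2,4,4-tetramethylcyclohex-5-ene-1,3-dione, via lactone enolate 22 (not isolated), via cyclobutanolate 23 (not isolated), via ring-opened enolate 24 (not isolated)
Conditions: LiN(i-Pr)2 (2.2 equiv), THF, −78 °C; 21 (1.2 equiv), −78 °C → rt; aq. NH4Cl
Reagents that add atoms: none
Why: Proposed new method: lithium enolate 22 should add to a strained carbonyl of 21 to give 23, retro-Claisen cleavage of the four-membered ring should give ketone enolate 24, and Dieckmann-type attack of 24 on the aryl lactone carbonyl should expel the C8a phenoxide and close the six-membered triketone, whose irreversible deprotonation drives the sequence; the closest known reaction types are the alkoxide-induced retro-Claisen opening of 21 to 2,2,4-trimethyl-3-oxopentanoates and the Dieckmann cyclisation of δ-keto esters to cyclohexane-1,3-diones, and the C1' centre, which is not α to a carbonyl group, is not touched.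

Step 11
Reactants: 26 ethyl (3S)-3-hydroxy-3-phenylpropanoate
Product: 27 ethyl (3S)-3-phenyl-3-(TES-oxy)propanoate
Conditions: TESCl, imidazole, CH2Cl2, 0 °C
Reagents that add atoms: chlorotriethylsilane, CC[Si](Cl)(CC)CC
Why: Silylation of the secondary benzylic alcohol with a group that survives organolithium addition and is later removed by dilute acid without loss of the aryl silyl ether.

Step 12
Reactants: 27 ethyl (3S)-3-phenyl-3-(TES-oxy)propanoate
Product: 28 (3S)-N-methoxy-N-methyl-3-phenyl-3-(TES-oxy)propanamide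
Conditions: MeNHOMe·HCl (1.5 equiv), i-PrMgCl (3.0 equiv), THF, −20 → 0 °C
Reagents that add atoms: N,O-dimethylhydroxylamine hydrochloride, CNOC.Cl
Why: Direct Weinreb amidation of an ester with the magnesium amide of N,O-dimethylhydroxylamine, under which the protected carbinol centre stays S.

Step 13
Reactants: 25 6-[(1S)-1-{3-bromo-4-ethoxy-2-hydroxy-5-methyl-6-(TIPS-oxy)phenyl}-3-methylbutyl]-5-hydroxy-2,2,4,4-tetramethylcyclohex-5-ene-1,3-dione; 28 (3S)-N-methoxy-N-methyl-3-phenyl-3-(TES-oxy)propanamide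
Product: 31 6-[(1S)-1-{4-ethoxy-2-hydroxy-3-[(3S)-3-hydroxy-3-phenylpropanoyl]-5-methyl-6-(TIPS-oxy)phenyl}-3-methylbutyl]-5-hydroxy-2,2,4,4-tetramethylcyclohex-5-ene-1,3-dione, via aryllithium 29 (not isolated), via silyl ether ketone 30 (not isolated)
Conditions: NaH (2.1 equiv), THF, 0 °C; t-BuLi (2.1 equiv), −78 °C; 28 (1.3 equiv), −78 → 0 °C; then 1 M aq. HCl, THF, rt
Reagents that add atoms: none
Why: Bromine–lithium exchange on the doubly deprotonated substrate (phenoxide and triketone enolate, the latter about as inert as a carboxylate and, as the anion, protected against retro-Michael loss of the C1' configuration) gives aryllithium 29, which adds once to the Weinreb amide through its chelated tetrahedral adduct, and dilute acid then releases ketone 30 and removes the triethylsilyl group without reaction at either stereocentre.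

Step 14
Reactants: 31 6-[(1S)-1-{4-ethoxy-2-hydroxy-3-[(3S)-3-hydroxy-3-phenylpropanoyl]-5-methyl-6-(TIPS-oxy)phenyl}-3-methylbutyl]-5-hydroxy-2,2,4,4-tetramethylcyclohex-5-ene-1,3-dione
Product: 32 (2R)-5-ethoxy-6-methyl-8-[(1S)-3-methyl-1-(triketone enol)butyl]-2-phenyl-7-(TIPS-oxy)-2,3-dihydro-4H-chromen-4-one
Conditions: PPh3 (3 equiv), DIAD (3 equiv), THF (0.01 M), 0 °C → rt
Reagents that add atoms: none
Why: Intramolecular Mitsunobu etherification in which the C8a phenol, the only free oxygen ortho to the ketone, displaces the activated benzylic oxygen by SN2 with inversion, so that the S carbinol gives C2 as R and ring C closes in the 6-exo-tet mode; the reagents are used in excess because the acidic triketone enol consumes one equivalent of betaine, and its hindered oxygen cannot reach the carbinol carbon through a ring of normal size.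

Step 15
Reactants: 32 (2R)-5-ethoxy-6-methyl-8-[(1S)-3-methyl-1-(triketone enol)butyl]-2-phenyl-7-(TIPS-oxy)-2,3-dihydro-4H-chromen-4-one
Product: 33 (2R)-5-hydroxy-6-methyl-8-[(1S)-3-methyl-1-(triketone enol)butyl]-2-phenyl-7-(TIPS-oxy)-2,3-dihydro-4H-chromen-4-one
Conditions: BCl3 (1 M in CH2Cl2, 3 equiv), CH2Cl2, −78 → 0 °C; then H2O
Reagents that add atoms: none
Why: Chelation-controlled dealkylation, in which BCl3 binds the C4 carbonyl and the peri C5 oxygen and chloride removes the ethyl group, the usual way to free the 5-hydroxyl of a flavanone; the hindered C7 silyl ether keeps that oxygen away from the triketone while the Lewis acid is present.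

Step 16
Reactants: 33 (2R)-5-hydroxy-6-methyl-8-[(1S)-3-methyl-1-(triketone enol)butyl]-2-phenyl-7-(TIPS-oxy)-2,3-dihydro-4H-chromen-4-one
Product: 34 (2R)-5,7-dihydroxy-8-[(1S)-1-(2-hydroxy-3,3,5,5-tetramethyl-4,6-dioxocyclohex-1-en-1-yl)-3-methylbutyl]-6-methyl-2-phenyl-2,3-dihydro-4H-chromen-4-one (CNP0249552.1)
Conditions: TBAF (1.2 equiv), AcOH (1.5 equiv), THF, 0 °C
Reagents that add atoms: none
Why: Fluoride cleavage of the aryl silyl ether, buffered with acetic acid so that the flavanone is not opened to the chalcone and C2 is not epimerised.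

Compound list

1 | 3-isobutylglutaric anhydride [4-(2-methylpropyl)oxane-2,6-dione] | CC(C)CC1CC(=O)OC(=O)C1 | starting material
2 | (3R)-3-(2-ethoxy-2-oxoethyl)-5-methylhexanoic acid | CCOC(=O)C[C@H](CC(C)C)CC(=O)O | intermediate
3 | ethyl (3S)-5-methyl-3-{2-[(3-methyloxetan-3-yl)methoxy]-2-oxoethyl}hexanoate | CCOC(=O)C[C@H](CC(C)C)CC(=O)OCC1(C)COC1 | intermediate
4 | ethyl (3S)-5-methyl-3-[(4-methyl-2,6,7-trioxabicyclo[2.2.2]octan-1-yl)methyl]hexanoate | CCOC(=O)C[C@H](CC(C)C)CC12OCC(C)(CO1)CO2 | intermediate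
5 | ethyl (3R)-2-bromo-5-methyl-3-[(4-methyl-2,6,7-trioxabicyclo[2.2.2]octan-1-yl)methyl]hexanoate (C2 epimers) | CCOC(=O)C(Br)[C@H](CC(C)C)CC12OCC(C)(CO1)CO2 | intermediate
6 | ethyl (3R)-2,2-dibromo-5-methyl-3-[(4-methyl-2,6,7-trioxabicyclo[2.2.2]octan-1-yl)methyl]hexanoate | CCOC(=O)C(Br)(Br)[C@H](CC(C)C)CC12OCC(C)(CO1)CO2 | intermediate
7 | lithium (3R)-5-methyl-3-[(4-methyl-2,6,7-trioxabicyclo[2.2.2]octan-1-yl)methyl]hex-1-yn-1-olate | [Li+].[O-]C#C[C@H](CC(C)C)CC12OCC(C)(CO1)CO2 | intermediate
8 | triisopropyl({(3R)-5-methyl-3-[(4-methyl-2,6,7-trioxabicyclo[2.2.2]octan-1-yl)methyl]hex-1-yn-1-yl}oxy)silane | CC(C)[Si](C(C)C)(C(C)C)OC#C[C@H](CC(C)C)CC12OCC(C)(CO1)CO2 | intermediate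
9 | acetone | CC(C)=O | starting material
10 | 1-ethoxypropyne | CCOC#CC | starting material
11 | ketene | C=C=O | intermediate
12 | 3-ethoxy-2-methylcyclobut-2-en-1-one | CCOC1=C(C)C(=O)C1 | intermediate
13 | 3-ethoxy-2-methylbuta-1,3-dien-1-one (vinylketene) | C=C(OCC)C(C)=C=O | intermediate
14 | 4-(1-ethoxyethenyl)-4-methyl-2-[(2R)-4-methyl-1-(4-methyl-2,6,7-trioxabicyclo[2.2.2]octan-1-yl)pentan-2-yl]-3-[(triisopropylsilyl)oxy]cyclobut-2-en-1-one (C4 epimers) | C=C(OCC)C1(C)C(=O)C([C@H](CC(C)C)CC23OCC(C)(CO2)CO3)=C1O[Si](C(C)C)(C(C)C)C(C)C | intermediate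
15 | 5-ethoxy-4-methyl-2-[(2R)-4-methyl-1-(4-methyl-2,6,7-trioxabicyclo[2.2.2]octan-1-yl)pentan-2-yl]-3-[(triisopropylsilyl)oxy]hexa-1,3,5-trien-1-one (dienylketene) | O=C=C([C@H](CC(C)C)CC12OCC(C)(CO1)CO2)C(O[Si](C(C)C)(C(C)C)C(C)C)=C(C)C(OCC)=C | intermediate
16 | 5-ethoxy-4-methyl-2-[(2R)-4-methyl-1-(4-methyl-2,6,7-trioxabicyclo[2.2.2]octan-1-yl)pentan-2-yl]-3-[(triisopropylsilyl)oxy]cyclohexa-2,4-dien-1-one | O=C1CC(OCC)=C(C)C(O[Si](C(C)C)(C(C)C)C(C)C)=C1[C@H](CC(C)C)CC23OCC(C)(CO2)CO3 | intermediate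
17 | 5-ethoxy-4-methyl-2-[(2R)-4-methyl-1-(4-methyl-2,6,7-trioxabicyclo[2.2.2]octan-1-yl)pentan-2-yl]-3-[(triisopropylsilyl)oxy]phenol | Cc1c(OCC)cc(O)c([C@H](CC(C)C)CC23OCC(C)(CO2)CO3)c1O[Si](C(C)C)(C(C)C)C(C)C | intermediate
18 | 3-hydroxy-2-(hydroxymethyl)-2-methylpropyl (3R)-3-{4-ethoxy-2-hydroxy-5-methyl-6-[(triisopropylsilyl)oxy]phenyl}-5-methylhexanoate | Cc1c(OCC)cc(O)c([C@H](CC(C)C)CC(=O)OCC(C)(CO)CO)c1O[Si](C(C)C)(C(C)C)C(C)C | intermediate
19 | (4R)-7-ethoxy-6-methyl-4-(2-methylpropyl)-5-[(triisopropylsilyl)oxy]-3,4-dihydro-2H-chromen-2-one | CCOc1cc2OC(=O)C[C@@H](CC(C)C)c2c(O[Si](C(C)C)(C(C)C)C(C)C)c1C | intermediate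
20 | (4R)-8-bromo-7-ethoxy-6-methyl-4-(2-methylpropyl)-5-[(triisopropylsilyl)oxy]-3,4-dihydro-2H-chromen-2-one | CCOc1c(Br)c2OC(=O)C[C@@H](CC(C)C)c2c(O[Si](C(C)C)(C(C)C)C(C)C)c1C | intermediate
21 | 2,2,4,4-tetramethylcyclobutane-1,3-dione | CC1(C)C(=O)C(C)(C)C1=O | starting material
22 | lithium enolate of 20 [lithium (4R)-8-bromo-7-ethoxy-6-methyl-4-(2-methylpropyl)-5-[(triisopropylsilyl)oxy]-4H-chromen-2-olate] | CCOc1c(Br)c2OC([O-])=C[C@@H](CC(C)C)c2c(O[Si](C(C)C)(C(C)C)C(C)C)c1C.[Li+] | intermediate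
23 | lithium 1-{(4R)-8-bromo-7-ethoxy-6-methyl-4-(2-methylpropyl)-2-oxo-5-[(triisopropylsilyl)oxy]-3,4-dihydro-2H-chromen-3-yl}-2,2,4,4-tetramethyl-3-oxocyclobutan-1-olate (C3 epimers) | CCOc1c(Br)c2OC(=O)C(C3([O-])C(C)(C)C(=O)C3(C)C)[C@@H](CC(C)C)c2c(O[Si](C(C)C)(C(C)C)C(C)C)c1C.[Li+] | intermediate
24 | lithium enolate of (4R)-8-bromo-7-ethoxy-6-methyl-4-(2-methylpropyl)-3-(2,2,4-trimethyl-3-oxopentanoyl)-5-[(triisopropylsilyl)oxy]-3,4-dihydro-2H-chromen-2-one (isopropyl ketone enolate, C3 epimers) | CCOc1c(Br)c2OC(=O)C(C(=O)C(C)(C)C([O-])=C(C)C)[C@@H](CC(C)C)c2c(O[Si](C(C)C)(C(C)C)C(C)C)c1C.[Li+] | intermediate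
25 | 6-[(1S)-1-{3-bromo-4-ethoxy-2-hydroxy-5-methyl-6-[(triisopropylsilyl)oxy]phenyl}-3-methylbutyl]-5-hydroxy-2,2,4,4-tetramethylcyclohex-5-ene-1,3-dione | CCOc1c(Br)c(O)c([C@H](CC(C)C)C2=C(O)C(C)(C)C(=O)C(C)(C)C2=O)c(O[Si](C(C)C)(C(C)C)C(C)C)c1C | intermediate
26 | ethyl (3S)-3-hydroxy-3-phenylpropanoate | CCOC(=O)C[C@H](O)c1ccccc1 | starting material
27 | ethyl (3S)-3-phenyl-3-[(triethylsilyl)oxy]propanoate | CCOC(=O)C[C@H](O[Si](CC)(CC)CC)c1ccccc1 | intermediate
28 | (3S)-N-methoxy-N-methyl-3-phenyl-3-[(triethylsilyl)oxy]propanamide | CON(C)C(=O)C[C@H](O[Si](CC)(CC)CC)c1ccccc1 | intermediate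
29 | aryllithium from 25 as its disodium phenoxide/enolate salt | CCOc1c([Li])c([O-])c([C@H](CC(C)C)C2=C([O-])C(C)(C)C(=O)C(C)(C)C2=O)c(O[Si](C(C)C)(C(C)C)C(C)C)c1C.[Na+].[Na+] | intermediate
30 | 6-[(1S)-1-{4-ethoxy-2-hydroxy-5-methyl-3-[(3S)-3-phenyl-3-[(triethylsilyl)oxy]propanoyl]-6-[(triisopropylsilyl)oxy]phenyl}-3-methylbutyl]-5-hydroxy-2,2,4,4-tetramethylcyclohex-5-ene-1,3-dione | CCOc1c(C(=O)C[C@H](O[Si](CC)(CC)CC)c2ccccc2)c(O)c([C@H](CC(C)C)C2=C(O)C(C)(C)C(=O)C(C)(C)C2=O)c(O[Si](C(C)C)(C(C)C)C(C)C)c1C | intermediate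
31 | 6-[(1S)-1-{4-ethoxy-2-hydroxy-3-[(3S)-3-hydroxy-3-phenylpropanoyl]-5-methyl-6-[(triisopropylsilyl)oxy]phenyl}-3-methylbutyl]-5-hydroxy-2,2,4,4-tetramethylcyclohex-5-ene-1,3-dione | CCOc1c(C(=O)C[C@H](O)c2ccccc2)c(O)c([C@H](CC(C)C)C2=C(O)C(C)(C)C(=O)C(C)(C)C2=O)c(O[Si](C(C)C)(C(C)C)C(C)C)c1C | intermediate
32 | (2R)-5-ethoxy-8-[(1S)-1-(2-hydroxy-3,3,5,5-tetramethyl-4,6-dioxocyclohex-1-en-1-yl)-3-methylbutyl]-6-methyl-2-phenyl-7-[(triisopropylsilyl)oxy]-2,3-dihydro-4H-chromen-4-one | CCOc1c(C)c(O[Si](C(C)C)(C(C)C)C(C)C)c([C@H](CC(C)C)C2=C(O)C(C)(C)C(=O)C(C)(C)C2=O)c2O[C@@H](c3ccccc3)CC(=O)c12 | intermediate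
33 | (2R)-5-hydroxy-8-[(1S)-1-(2-hydroxy-3,3,5,5-tetramethyl-4,6-dioxocyclohex-1-en-1-yl)-3-methylbutyl]-6-methyl-2-phenyl-7-[(triisopropylsilyl)oxy]-2,3-dihydro-4H-chromen-4-one | Cc1c(O)c2c(c([C@H](CC(C)C)C3=C(O)C(C)(C)C(=O)C(C)(C)C3=O)c1O[Si](C(C)C)(C(C)C)C(C)C)O[C@@H](c1ccccc1)CC2=O | intermediate
34 | (2R)-5,7-dihydroxy-8-[(1S)-1-(2-hydroxy-3,3,5,5-tetramethyl-4,6-dioxocyclohex-1-en-1-yl)-3-methylbutyl]-6-methyl-2-phenyl-2,3-dihydro-4H-chromen-4-one | Cc1c(O)c2c(c([C@H](CC(C)C)C3=C(O)C(C)(C)C(=O)C(C)(C)C3=O)c1O)O[C@@H](c1ccccc1)CC2=O | target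

Total step count: 16. Longest linear sequence: 13 steps (steps 1–5, 7–10 and 13–16); steps 6, 11 and 12 make the two side fragments.

Steps most likely to fail

1. Step 10 (proposed new method). After the four-membered ring has opened, proton transfer from the strongly acidic β-dicarbonyl C–H may quench the ketone enolate before it attacks the lactone carbonyl, or the lactone enolate may fragment to a ketene and a phenoxide before it adds to the dione. The fallback uses known chemistry, sets out from 20 and 21 and comes back at 25; it divides the cascade into a crossed Claisen acylation and a separate Dieckmann-type closure. Dione 21 is opened with NaOMe in methanol to methyl 2,2,4-trimethyl-3-oxopentanoate F1, which is saponified with LiOH to 2,2,4-trimethyl-3-oxopentanoic acid F2 and converted with oxalyl chloride into 2,2,4-trimethyl-3-oxopentanoyl chloride F3. The lithium enolate of 20 (LiN(SiMe3)2, 2 equiv, THF, −78 °C) is C-acylated with F3 to give (4R)-8-bromo-7-ethoxy-6-methyl-4-(2-methylpropyl)-3-(2,2,4-trimethyl-3-oxopentanoyl)-5-[(triisopropylsilyl)oxy]-3,4-dihydro-2H-chromen-2-one F4. With LiN(i-Pr)2 (2.2 equiv) F4 forms its dianion, whose isopropyl ketone enolate attacks the lactone carbonyl, releases the C8a phenoxide and gives 25.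

2. Step 7. The alkoxy group stabilises the cyclobutenone, so ring opening may need temperatures at which the siloxyalkyne isomerises to a silylketene or the vinylketene is consumed by dimerisation, and the annulation stalls. The fallback sets out from 8 and comes back at 17; it makes the same vinylketene 13 at room temperature by a photochemical Wolff rearrangement, the diazo ketone variant of the same benzannulation, so the bonds formed and the ring closed do not change. 1-Ethoxyvinyllithium and N-methoxy-N-methylpropanamide give 2-ethoxypent-1-en-3-one F5; detrifluoroacetylative diazo transfer (LiN(SiMe3)2, CF3CO2CH2CF3, then MsN3, Et3N) gives 2-diazo-4-ethoxypent-4-en-3-one F6. Irradiation of F6 with 8 in CH2Cl2 causes a 1,2-shift of the ethoxyvinyl group with loss of nitrogen to give 13, which enters the [2+2], 4π and 6π sequence and, after gentle heating, gives 17.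

3. Step 14. The acidic triketone enol may intercept the betaine, and the activated benzylic oxygen may then be lost by elimination to the chalcone, whose oxa-Michael ring closure is not stereoselective, so that the configuration at C2 erodes. The fallback sets out from 31 and comes back at 33; it masks the enol before the cyclisation. Trimethylsilyldiazomethane in toluene/methanol methylates only the strongly acidic enol and gives 6-[(1S)-1-{4-ethoxy-2-hydroxy-3-[(3S)-3-hydroxy-3-phenylpropanoyl]-5-methyl-6-[(triisopropylsilyl)oxy]phenyl}-3-methylbutyl]-5-methoxy-2,2,4,4-tetramethylcyclohex-5-ene-1,3-dione F7. Mitsunobu closure with the usual 1.5 equivalents of PPh3 and DIAD gives (2R)-5-ethoxy-8-[(1S)-1-(2-methoxy-3,3,5,5-tetramethyl-4,6-dioxocyclohex-1-en-1-yl)-3-methylbutyl]-6-methyl-2-phenyl-7-[(triisopropylsilyl)oxy]-2,3-dihydro-4H-chromen-4-one F8. BCl3 then removes the peri ethyl group, and hydrolysis of the vinylogous methyl ester with dilute aqueous HCl in THF gives 33.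

Further compounds

F1 | step 10 | methyl 2,2,4-trimethyl-3-oxopentanoate | COC(=O)C(C)(C)C(=O)C(C)C
F2 | step 10 | 2,2,4-trimethyl-3-oxopentanoic acid | OC(=O)C(C)(C)C(=O)C(C)C
F3 | step 10 | 2,2,4-trimethyl-3-oxopentanoyl chloride | ClC(=O)C(C)(C)C(=O)C(C)C
F4 | step 10 | (4R)-8-bromo-7-ethoxy-6-methyl-4-(2-methylpropyl)-3-(2,2,4-trimethyl-3-oxopentanoyl)-5-[(triisopropylsilyl)oxy]-3,4-dihydro-2H-chromen-2-one | CCOc1c(Br)c2OC(=O)C(C(=O)C(C)(C)C(=O)C(C)C)[C@@H](CC(C)C)c2c(O[Si](C(C)C)(C(C)C)C(C)C)c1C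
F5 | step 7 | 2-ethoxypent-1-en-3-one | C=C(OCC)C(=O)CC
F6 | step 7 | 2-diazo-4-ethoxypent-4-en-3-one | C=C(OCC)C(=O)C(C)=[N+]=[N-]
F7 | step 14 | 6-[(1S)-1-{4-ethoxy-2-hydroxy-3-[(3S)-3-hydroxy-3-phenylpropanoyl]-5-methyl-6-[(triisopropylsilyl)oxy]phenyl}-3-methylbutyl]-5-methoxy-2,2,4,4-tetramethylcyclohex-5-ene-1,3-dione | CCOc1c(C(=O)C[C@H](O)c2ccccc2)c(O)c([C@H](CC(C)C)C2=C(OC)C(C)(C)C(=O)C(C)(C)C2=O)c(O[Si](C(C)C)(C(C)C)C(C)C)c1C
F8 | step 14 | (2R)-5-ethoxy-8-[(1S)-1-(2-methoxy-3,3,5,5-tetramethyl-4,6-dioxocyclohex-1-en-1-yl)-3-methylbutyl]-6-methyl-2-phenyl-7-[(triisopropylsilyl)oxy]-2,3-dihydro-4H-chromen-4-one | CCOc1c(C)c(O[Si](C(C)C)(C(C)C)C(C)C)c([C@H](CC(C)C)C2=C(OC)C(C)(C)C(=O)C(C)(C)C2=O)c2O[C@@H](c3ccccc3)CC(=O)c12
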